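Nothing leaves a closed flask of constant volume, so a reading in percent of the charge, multiplied by the charge, is a concentration.

| flask | solid substrate | enzyme | remark | time |
|---|---|---|---|---|
| delta | 0.034 M | 0.015 mol% | run made earlier |  |
| alpha | 0.075 M | 0.015 mol% | run made earlier |  |
| zeta | 0.050 M | 0.03 mol% | run made earlier |  |
| flask | 0.050 M | 0.015 mol% |  | 2.0 h |

| run | time / h | product / % | solid substrate / % |
|---|---|---|---|
| delta | 0.667 | 6.9 | 83.5 |
| delta | 1.33 | 12.3 | 71.8 |
| delta | 2.00 | 16.5 | 58.3 |
| delta | 2.50 | 21.5 | 51.5 |
| alpha | 0.333 | 0.4 | 94.9 |
| alpha | 0.833 | 5.3 | 91.5 |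
| alpha | 1.50 | 8.2 | 85.0 |
| alpha | 2.50 | 10.6 | 78.3 |
| zeta | 0.200 | 1.2 | 96.1 |
| zeta | 0.417 | 4.1 | 92.6 |
| zeta | 1.00 | 8.0 | 85.8 |
| zeta | 2.50 | 17.6 | 66.1 |

(readings scatter by 1 percentage point)

- as a solid, counted per litre of solution: solid substrate
- reactions considered so far: starting material + enzyme -> product + enzyme; solid substrate <-> starting material; 2 enzyme -> spent catalyst; starting material <-> dormant form
- at the start none of the solid substrate is in solution

1. product at 2.0 h, in percent of the solid substrate charged
2. the change that raises the amount of product at 2.0 h, in percent of the solid substrate charged most ("none" if none brings more than 2 percentage points) (south-west / west / south / none)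
3. amount of product at 2.0 h, in percent of the solid substrate charged, after south-west

- south-west: doubling the amount of enzyme, all else as stated
- west: doubling the dissolution coefficient of the solid substrate, all else as stated
- south: doubling the solubility of the solid substrate, all else as stated

1. The bench rule says that a percent yield carries over from one charge to another at the same loading. Delta read 16.5% at 2.00 h. Alpha, midway between its readings at 1.50 h and 2.50 h, gives 9.40%.

2. The rule breaks here: the gap is 7.1 percentage points, against a scatter of 1 point. At the last readings the percentages stand in a ratio of 2.03, and the charges in a ratio of 2.21. So in these readings the percent falls about as the charge rises, which reads as zero order in the charge.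

3. I therefore carry concentration instead. Delta gives 5.61 mM and alpha 7.05 mM. Their mean is c_product, the concentration of product at 2.0 h at this loading, taken as independent of the charge: 6.33 mM.

4. For this flask, c_product divided by 0.050 M gives 12.7%. Zeta, read between 1.00 h and 2.50 h, gives 14.4% for south-west.

5. The forecast gives 13% for this flask, 14.8% after south-west (above mine) and south as the best change, holding that “Doubling solubility doubles both the driving force and the dissolved level”.

6. The flask gives 12.7%; south-west gives 13.7%, and south is best, gaining 11 points.

    starting material + enzyme → product + enzyme, rate k1*[starting material]*[enzyme]/(1 + ([starting material]/Km1) + ([product]/Kp1)) (25.0 mM, 0.0770 M, k = 16000 M⁻¹ min⁻¹)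
    solid substrate ⇌ starting material, rate k2*(cs2 - [starting material]) while solid is left; crystals form when [starting material] > cs2 (solubility = 12.0 mM, k = 0.0120 min⁻¹)
    2 enzyme → spent catalyst (k = 4000 M⁻¹ min⁻¹)
    starting material ⇌ dormant form (K = 1.20, k = 0.0420 min⁻¹)

7. At 2.00 h this flask holds 12.2% of its enzyme as enzyme and 87.8% as spent catalyst, with 72.1% of the solid substrate still solid. Carried to a charge of 0.0886 M at the same loading and time, c_product reads 7.15%, a shift of 5.5 points from this flask. The simulated flask at that charge has moved by 5 points.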